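**Strategy.** Ring A is cut at C3–C4 and C5–C6, so that C6–C1–C2–C3 come from a 2-pyrone and C4–C5 from an O-silyl ynol ether. The plan exploits that in ring A the C4 oxygen sits para to the C1 acyl group while C6 carries only hydrogen: a 5-acyl-2-pyrone accepts the carbon-nucleophilic end of an oxygenated alkyne at its free C6, and the bridged lactone then ejects CO2. One thermal operation thus delivers the pentasubstituted arene with both side chains in place. The diene is a 4-silyloxy-3-methyl-2-pyrone bearing the L-tyrosine-derived (S)-2-silyloxy-3-arylpropanoyl group at C5; the dienophile is the prenyl-substituted triisopropylsilyl ynol ether.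

Key step: step 9

Assumption: tert-butyl 2-methyl-3-oxobutanoate (5) is taken as a catalogue compound and is racemic; C2 of 7 and 9, the enamine geometry of 9 and the bridgeheads of 18 are therefore undefined, which is harmless because these centres become sp2 or disappear.

Step 1
Reactants: 1 L-tyrosine
Product: 2 (S)-2-hydroxy-3-(4-hydroxyphenyl)propanoic acid
Conditions: NaNO2, 1 M H2SO4, H2O, 0 °C to rt
Reagents that add atoms: water, O
Why: Diazotisation and hydroxy-deamination of an α-amino acid: the neighbouring carboxylate expels N2 to an α-lactone that water reopens, so two inversions should return the (S) configuration (net retention).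

Step 2
Reactants: 2 (S)-2-hydroxy-3-(4-hydroxyphenyl)propanoic acid
Product: 3 (S)-2-hydroxy-3-(4-hydroxyphenyl)-N-methoxy-N-methylpropanamide
Conditions: MeNHOMe·HCl, EDC·HCl, HOBt, N-methylmorpholine, DMF, 0 °C to rt
Reagents that add atoms: N,O-dimethylhydroxylamine hydrochloride, CNOC.Cl
Why: Carbodiimide/HOBt amide coupling to the Weinreb amide; the amine should outcompete the free phenol and secondary alcohol for the active ester, and the stereocentre is not involved.

Step 3
Reactants: 3 (S)-2-hydroxy-3-(4-hydroxyphenyl)-N-methoxy-N-methylpropanamide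
Product: 4 (S)-2-(tert-butyldimethylsilyloxy)-3-[4-(tert-butyldimethylsilyloxy)phenyl]-N-methoxy-N-methylpropanamide
Conditions: TBSCl (2.5 equiv), imidazole, DMF, rt
Reagents that add atoms: tert-butyldimethylsilyl chloride, C[Si](C)(Cl)C(C)(C)C
Why: Imidazole-promoted O-silylation should cap the phenol and the secondary alcohol as ethers that survive the base, acid and heat of the later steps and fall to fluoride at the end.

Step 4
Reactants: 4 (S)-2-(tert-butyldimethylsilyloxy)-3-[4-(tert-butyldimethylsilyloxy)phenyl]-N-methoxy-N-methylpropanamide; 5 tert-butyl 2-methyl-3-oxobutanoate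
Product: 7 tert-butyl (6S)-6-(tert-butyldimethylsilyloxy)-7-[4-(tert-butyldimethylsilyloxy)phenyl]-2-methyl-3,5-dioxoheptanoate, via dilithium dienolate 6 (not isolated)
Conditions: 5 (2.5 equiv), LiN(i-Pr)2 (4.9 equiv), THF, −78 to 0 °C; then 4, −78 to −20 °C; AcOH quench
Reagents that add atoms: none
Why: γ-Acylation of an acetoacetate dianion by a Weinreb amide (Claisen-type condensation): the terminal carbanion is the more nucleophilic site, the chelated tetrahedral adduct prevents over-addition until the quench, and the α-silyloxy (S) centre should not be deprotonated at low temperature without free amide base.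

Step 5
Reactants: 7 tert-butyl (6S)-6-(tert-butyldimethylsilyloxy)-7-[4-(tert-butyldimethylsilyloxy)phenyl]-2-methyl-3,5-dioxoheptanoate; 8 N,N-dimethylformamide dimethyl acetal
Product: 9 tert-butyl (6S)-6-(tert-butyldimethylsilyloxy)-7-[4-(tert-butyldimethylsilyloxy)phenyl]-4-[(dimethylamino)methylidene]-2-methyl-3,5-dioxoheptanoate
Conditions: 8 (1.3 equiv), toluene, rt
Reagents that add atoms: none
Why: Aminomethylenation of an active methylene group by an amide acetal; only C4, flanked by two ketones and carrying two hydrogens, can condense, since C2 is a methine.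

Step 6
Reactants: 9 tert-butyl (6S)-6-(tert-butyldimethylsilyloxy)-7-[4-(tert-butyldimethylsilyloxy)phenyl]-4-[(dimethylamino)methylidene]-2-methyl-3,5-dioxoheptanoate
Product: 10 5-{(2S)-2-(tert-butyldimethylsilyloxy)-3-[4-(tert-butyldimethylsilyloxy)phenyl]propanoyl}-4-hydroxy-3-methyl-2H-pyran-2-one
Conditions: CF3CO2H (3 equiv), CH2Cl2, 0 °C to rt
Reagents that add atoms: none
Why: Acid-triggered cyclocondensation of a 2-(aminomethylene)-3-oxo-1,5-dicarbonyl compound to a 4-hydroxy-2-pyrone (the enaminone ring closure familiar from chromones and 4-hydroxy-2-pyrone-5-carboxylates): the ester carbonyl oxygen adds to the protonated enaminone CH, then dimethylamine and isobutene leave, so the ring oxygen should end on the CH carbon only, because the ketone oxygen cannot lactonise a tert-butyl ester by acyl substitution.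

Step 7
Reactants: 10 5-{(2S)-2-(tert-butyldimethylsilyloxy)-3-[4-(tert-butyldimethylsilyloxy)phenyl]propanoyl}-4-hydroxy-3-methyl-2H-pyran-2-one
Product: 11 5-{(2S)-2-(tert-butyldimethylsilyloxy)-3-[4-(tert-butyldimethylsilyloxy)phenyl]propanoyl}-4-(tert-butyldimethylsilyloxy)-3-methyl-2H-pyran-2-one
Conditions: TBSCl (1.2 equiv), Et3N, CH2Cl2, 0 °C to rt; hexane, filtration, no aqueous work-up
Reagents that add atoms: tert-butyldimethylsilyl chloride, C[Si](C)(Cl)C(C)(C)C
Why: O-Silylation of a vinylogous carboxylic acid: the 4-hydroxyl of a 4-hydroxy-2-pyrone is as acidic as a carboxylic acid and is silylated like one, and the water-sensitive 4-silyloxy-2-pyrone is kept from water and silica and used crude.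

Step 8
Reactants: 12 ethyl 4-methylpent-3-enoate; 13 dibromomethane
Product: 17 5-methyl-1-(triisopropylsilyloxy)hex-4-en-1-yne, via dibromomethyllithium 14 (not isolated), via lithium dibromoenolate 15 (not isolated), via lithium ynolate 16 (not isolated)
Conditions: 13, lithium 2,2,6,6-tetramethylpiperidide, THF, −78 °C; 12; LiN(SiMe3)2; n-BuLi, −78 to 0 °C; TIPSOTf, −78 °C to rt
Reagents that add atoms: triisopropylsilyl trifluoromethanesulfonate, CC(C)[Si](OS(=O)(=O)C(F)(F)F)(C(C)C)C(C)C
Why: Kowalski ester homologation halted at the ynolate: LiCHBr2 adds to the ester, the dibromo enolate undergoes bromine–lithium exchange and 1,2-shift to the lithium ynolate, and the bulky silyl triflate should react on oxygen to give the isolable triisopropylsilyl ynol ether.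

Step 9
Reactants: 11 5-{(2S)-2-(tert-butyldimethylsilyloxy)-3-[4-(tert-butyldimethylsilyloxy)phenyl]propanoyl}-4-(tert-butyldimethylsilyloxy)-3-methyl-2H-pyran-2-one; 17 5-methyl-1-(triisopropylsilyloxy)hex-4-en-1-yne
Product: 19 (2S)-2-(tert-butyldimethylsilyloxy)-1-[2-(tert-butyldimethylsilyloxy)-3-methyl-5-(3-methylbut-2-en-1-yl)-4-(triisopropylsilyloxy)phenyl]-3-[4-(tert-butyldimethylsilyloxy)phenyl]propan-1-one, via 2-oxabicyclo[2.2.2]octadienone cycloadduct 18 (not isolated)
Conditions: 17 (2.5 equiv), toluene, 90 to 110 °C, sealed tube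
Reagents that add atoms: none
Why: Proposed new method: bond formation should start between the prenyl-substituted alkyne carbon, which carries the electron density pushed in by the silyloxy group, and C6 of the pyrone, a position that is unsubstituted and doubly activated (β to the ketone, vinylogous to the lactone carbonyl); ring carbon C3, α to the lactone carbonyl, then bonds to the oxygen-bearing alkyne carbon, in one asynchronous transition state or in two stages, and the strained bicyclic lactone 18 extrudes CO2 in a retro-Diels–Alder step that cannot reverse and gives the benzene ring directly at the correct oxidation level. The nearest established reaction type is the Diels–Alder reaction with inverse electron demand between 2-pyrones carrying a 5-carbonyl substituent (methyl coumalate and 5-acyl analogues) and ynamines, alkoxyalkynes or ketene acetals, in which the heteroatom of the dienophile ends para to the carbonyl group once CO2 has gone; thermal annulations of triisopropylsilyl ynol ethers with vinylketenes (Danheiser benzannulation) indicate that 17 tolerates hot toluene. Ring A closes as a six-membered carbocycle by intermolecular [4+2] cycloaddition followed by cycloreversion, with bond C5–C6 leading and bond C3–C4 (ring-A numbering) forming onto an sp carbon, which keeps the methyl-bearing C3 accessible. No stereocentre is created in 19, because the two bridgehead centres of 18 disappear on aromatisation, and the (S) centre is a spectator under neutral aprotic conditions. Only regiochemistry has to be controlled, the silyloxy carbon must end para to the ketone, and the polarised partners allow just this pairing: the electron-rich alkyne carbon matches the acceptor position C6 and the donor-bearing carbon is left for C3. Because the 4-silyloxy and 3-methyl substituents feed electron density into the diene, the cycloaddition may be sluggish; an excess of the strongly donor-substituted alkyne and heating are meant to compensate.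

Step 10
Reactants: 19 (2S)-2-(tert-butyldimethylsilyloxy)-1-[2-(tert-butyldimethylsilyloxy)-3-methyl-5-(3-methylbut-2-en-1-yl)-4-(triisopropylsilyloxy)phenyl]-3-[4-(tert-butyldimethylsilyloxy)phenyl]propan-1-one
Product: 20 Lespeflorin C5, (2S)-1-[2,4-dihydroxy-3-methyl-5-(3-methylbut-2-en-1-yl)phenyl]-2-hydroxy-3-(4-hydroxyphenyl)propan-1-one
Conditions: Bu4NF (6 equiv), AcOH (6 equiv), THF, 0 °C to rt
Reagents that add atoms: none
Why: Fluoride-mediated global desilylation: the three aryl silyl ethers should cleave quickly and the secondary ether more slowly, while the acetic acid buffer keeps the medium non-basic and only weakly acidic, so the α-hydroxy ketone should not epimerise and the ortho-prenyl phenol should not cyclise to a chroman.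

**Compound list**

1 | L-tyrosine, (S)-2-amino-3-(4-hydroxyphenyl)propanoic acid | N[C@@H](Cc1ccc(O)cc1)C(=O)O | starting material
2 | (S)-2-hydroxy-3-(4-hydroxyphenyl)propanoic acid | O[C@@H](Cc1ccc(O)cc1)C(=O)O | intermediate
3 | (S)-2-hydroxy-3-(4-hydroxyphenyl)-N-methoxy-N-methylpropanamide | CON(C)C(=O)[C@@H](O)Cc1ccc(O)cc1 | intermediate
4 | (S)-2-(tert-butyldimethylsilyloxy)-3-[4-(tert-butyldimethylsilyloxy)phenyl]-N-methoxy-N-methylpropanamide | CON(C)C(=O)[C@@H](O[Si](C)(C)C(C)(C)C)Cc1ccc(O[Si](C)(C)C(C)(C)C)cc1 | intermediate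
5 | tert-butyl 2-methyl-3-oxobutanoate (racemic) | CC(=O)C(C)C(=O)OC(C)(C)C | starting material
6 | dilithium dienolate of tert-butyl 2-methyl-3-oxobutanoate | C=C(O[Li])C(C)=C(O[Li])OC(C)(C)C | intermediate (not isolated)
7 | tert-butyl (6S)-6-(tert-butyldimethylsilyloxy)-7-[4-(tert-butyldimethylsilyloxy)phenyl]-2-methyl-3,5-dioxoheptanoate (C2 epimers, keto form drawn) | CC(C)(C)OC(=O)C(C)C(=O)CC(=O)[C@@H](O[Si](C)(C)C(C)(C)C)Cc1ccc(O[Si](C)(C)C(C)(C)C)cc1 | intermediate
8 | N,N-dimethylformamide dimethyl acetal | COC(OC)N(C)C | starting material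
9 | tert-butyl (6S)-6-(tert-butyldimethylsilyloxy)-7-[4-(tert-butyldimethylsilyloxy)phenyl]-4-[(dimethylamino)methylidene]-2-methyl-3,5-dioxoheptanoate | CC(C)(C)OC(=O)C(C)C(=O)C(=CN(C)C)C(=O)[C@@H](O[Si](C)(C)C(C)(C)C)Cc1ccc(O[Si](C)(C)C(C)(C)C)cc1 | intermediate
10 | 5-{(2S)-2-(tert-butyldimethylsilyloxy)-3-[4-(tert-butyldimethylsilyloxy)phenyl]propanoyl}-4-hydroxy-3-methyl-2H-pyran-2-one | O=C1OC=C(C(=O)[C@@H](O[Si](C)(C)C(C)(C)C)Cc2ccc(O[Si](C)(C)C(C)(C)C)cc2)C(O)=C1C | intermediate
11 | 5-{(2S)-2-(tert-butyldimethylsilyloxy)-3-[4-(tert-butyldimethylsilyloxy)phenyl]propanoyl}-4-(tert-butyldimethylsilyloxy)-3-methyl-2H-pyran-2-one | O=C1OC=C(C(=O)[C@@H](O[Si](C)(C)C(C)(C)C)Cc2ccc(O[Si](C)(C)C(C)(C)C)cc2)C(O[Si](C)(C)C(C)(C)C)=C1C | intermediate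
12 | ethyl 4-methylpent-3-enoate | CCOC(=O)CC=C(C)C | starting material
13 | dibromomethane | BrCBr | starting material
14 | dibromomethyllithium | [Li]C(Br)Br | intermediate (not isolated)
15 | lithium 1,1-dibromo-5-methylhexa-1,4-dien-2-olate | CC(C)=CCC(O[Li])=C(Br)Br | intermediate (not isolated)
16 | lithium 5-methylhex-4-en-1-yn-1-olate | CC(C)=CCC#CO[Li] | intermediate (not isolated)
17 | 5-methyl-1-(triisopropylsilyloxy)hex-4-en-1-yne | CC(C)=CCC#CO[Si](C(C)C)(C(C)C)C(C)C | intermediate
18 | 2-oxabicyclo[2.2.2]octa-5,7-dien-3-one cycloadduct: C4 methyl, C5 tert-butyldimethylsilyloxy, C6 (2S)-acyl side chain, C7 3-methylbut-2-enyl, C8 triisopropylsilyloxy; both bridgehead diastereomers | CC12C(=O)OC(C(CC=C(C)C)=C1O[Si](C(C)C)(C(C)C)C(C)C)C(C(=O)[C@@H](O[Si](C)(C)C(C)(C)C)Cc1ccc(O[Si](C)(C)C(C)(C)C)cc1)=C2O[Si](C)(C)C(C)(C)C | intermediate (not isolated)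
19 | (2S)-2-(tert-butyldimethylsilyloxy)-1-[2-(tert-butyldimethylsilyloxy)-3-methyl-5-(3-methylbut-2-en-1-yl)-4-(triisopropylsilyloxy)phenyl]-3-[4-(tert-butyldimethylsilyloxy)phenyl]propan-1-one | CC(C)=CCc1cc(C(=O)[C@@H](O[Si](C)(C)C(C)(C)C)Cc2ccc(O[Si](C)(C)C(C)(C)C)cc2)c(O[Si](C)(C)C(C)(C)C)c(C)c1O[Si](C(C)C)(C(C)C)C(C)C | intermediate
20 | Lespeflorin C5, (2S)-1-[2,4-dihydroxy-3-methyl-5-(3-methylbut-2-en-1-yl)phenyl]-2-hydroxy-3-(4-hydroxyphenyl)propan-1-one | CC(C)=CCc1cc(C(=O)[C@@H](O)Cc2ccc(O)cc2)c(O)c(C)c1O | target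

**Step count.** Total: 10 steps. Longest linear sequence: 9 steps (steps 1 to 7, 9 and 10, from L-tyrosine); step 8 is the one-step side branch.

**Steps most likely to fail**

1. Step 9 (key step). The electron-enriched pyrone may react too slowly, so that thermal isomerisation or oligomerisation of the ynol ether takes over. The first dipolar adduct may also close through the ketone oxygen or at C5 (four-membered ring) instead of at C3. The fallback uses known chemistry and makes the aryl–acyl bond instead of building the ring; it sets out from Weinreb amide 4 and returns to the route at 20. Commercial 2-methylbenzene-1,3-diol would be dibrominated (Br2, CH2Cl2/AcOH, 0 °C) to 4,6-dibromo-2-methylbenzene-1,3-diol F1 and silylated (TIPSOTf, 2,6-lutidine, CH2Cl2) to 1,5-dibromo-3-methyl-2,4-bis(triisopropylsilyloxy)benzene F2. One bromine–lithium exchange (n-BuLi, 1.0 equiv, THF, −78 °C) should give [5-bromo-3-methyl-2,4-bis(triisopropylsilyloxy)phenyl]lithium F3, which is alkylated with prenyl bromide to 1-bromo-3-methyl-5-(3-methylbut-2-en-1-yl)-2,4-bis(triisopropylsilyloxy)benzene F4. A second exchange (t-BuLi, 2 equiv, Et2O, −78 °C) should give [3-methyl-5-(3-methylbut-2-en-1-yl)-2,4-bis(triisopropylsilyloxy)phenyl]lithium F5, which adds to 4 at −78 °C to give (2S)-2-(tert-butyldimethylsilyloxy)-3-[4-(tert-butyldimethylsilyloxy)phenyl]-1-[3-methyl-5-(3-methylbut-2-en-1-yl)-2,4-bis(triisopropylsilyloxy)phenyl]propan-1-one F6. The Bu4NF/AcOH treatment of step 10 should then convert F6 into 20. Both aryllithiums are kept at −78 °C to suppress oxygen-to-carbon silyl migration.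

2. Step 6. The tert-butyl ester may be cleaved before ring closure and the resulting β-keto acid may decarboxylate. The secondary silyl ether may be lost under anhydrous acid, or closure may go through the ketone oxygen. The fallback replaces alkyl–oxygen cleavage by enamine hydrolysis and acyl substitution in the methyl ester series; it sets out from 4 and returns at 10. Commercial methyl 2-methyl-3-oxobutanoate would be converted (LiN(i-Pr)2, THF, −78 to 0 °C) into its dilithium dienolate F7 and acylated by 4 to methyl (6S)-6-(tert-butyldimethylsilyloxy)-7-[4-(tert-butyldimethylsilyloxy)phenyl]-2-methyl-3,5-dioxoheptanoate F8. Acetal 8 should convert F8 into methyl (6S)-6-(tert-butyldimethylsilyloxy)-7-[4-(tert-butyldimethylsilyloxy)phenyl]-4-[(dimethylamino)methylidene]-2-methyl-3,5-dioxoheptanoate F9. Aqueous acid (1 M HCl, THF, rt) should hydrolyse the enamine to methyl (6S)-6-(tert-butyldimethylsilyloxy)-7-[4-(tert-butyldimethylsilyloxy)phenyl]-4-(hydroxymethylidene)-2-methyl-3,5-dioxoheptanoate F10. Its aldehyde-derived enol oxygen, the least hindered one, should lactonise onto the methyl ester with loss of methanol to give 10, so no β-keto acid is formed.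

3. Step 8. LiCHBr2 or the amide bases may deprotonate the acidic α-methylene of the β,γ-unsaturated ester in competition with carbonyl addition, and the double bond may migrate into conjugation. The fallback oxidises a lithium acetylide instead of homologating the ester; it sets out from 12 and returns at 17. Reduction (i-Bu2AlH, CH2Cl2, −78 °C) should give 4-methylpent-3-enal F11, which is used crude in a Corey–Fuchs olefination (CBr4, PPh3, CH2Cl2, 0 °C) to 1,1-dibromo-5-methylhexa-1,4-diene F12. Treatment with n-BuLi (2 equiv, THF, −78 °C) should convert F12 into lithium 5-methylhex-4-en-1-yn-1-ide F13. F13 is oxidised in the same flask with LiOOt-Bu (from t-BuOOH and LiN(SiMe3)2, −78 to 0 °C) to the ynolate 16 and silylated with TIPSOTf to 17.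

**Further compounds**

F1 | step 9 | 4,6-dibromo-2-methylbenzene-1,3-diol | Cc1c(O)c(Br)cc(Br)c1O
F2 | step 9 | 1,5-dibromo-3-methyl-2,4-bis(triisopropylsilyloxy)benzene | Cc1c(O[Si](C(C)C)(C(C)C)C(C)C)c(Br)cc(Br)c1O[Si](C(C)C)(C(C)C)C(C)C
F3 | step 9 | [5-bromo-3-methyl-2,4-bis(triisopropylsilyloxy)phenyl]lithium | [Li]c1cc(Br)c(O[Si](C(C)C)(C(C)C)C(C)C)c(C)c1O[Si](C(C)C)(C(C)C)C(C)C
F4 | step 9 | 1-bromo-3-methyl-5-(3-methylbut-2-en-1-yl)-2,4-bis(triisopropylsilyloxy)benzene | CC(C)=CCc1cc(Br)c(O[Si](C(C)C)(C(C)C)C(C)C)c(C)c1O[Si](C(C)C)(C(C)C)C(C)C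
F5 | step 9 | [3-methyl-5-(3-methylbut-2-en-1-yl)-2,4-bis(triisopropylsilyloxy)phenyl]lithium | [Li]c1cc(CC=C(C)C)c(O[Si](C(C)C)(C(C)C)C(C)C)c(C)c1O[Si](C(C)C)(C(C)C)C(C)C
F6 | step 9 | (2S)-2-(tert-butyldimethylsilyloxy)-3-[4-(tert-butyldimethylsilyloxy)phenyl]-1-[3-methyl-5-(3-methylbut-2-en-1-yl)-2,4-bis(triisopropylsilyloxy)phenyl]propan-1-one | CC(C)=CCc1cc(C(=O)[C@@H](O[Si](C)(C)C(C)(C)C)Cc2ccc(O[Si](C)(C)C(C)(C)C)cc2)c(O[Si](C(C)C)(C(C)C)C(C)C)c(C)c1O[Si](C(C)C)(C(C)C)C(C)C
F7 | step 6 | dilithium dienolate of methyl 2-methyl-3-oxobutanoate | C=C(O[Li])C(C)=C(O[Li])OC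
F8 | step 6 | methyl (6S)-6-(tert-butyldimethylsilyloxy)-7-[4-(tert-butyldimethylsilyloxy)phenyl]-2-methyl-3,5-dioxoheptanoate | COC(=O)C(C)C(=O)CC(=O)[C@@H](O[Si](C)(C)C(C)(C)C)Cc1ccc(O[Si](C)(C)C(C)(C)C)cc1
F9 | step 6 | methyl (6S)-6-(tert-butyldimethylsilyloxy)-7-[4-(tert-butyldimethylsilyloxy)phenyl]-4-[(dimethylamino)methylidene]-2-methyl-3,5-dioxoheptanoate | COC(=O)C(C)C(=O)C(=CN(C)C)C(=O)[C@@H](O[Si](C)(C)C(C)(C)C)Cc1ccc(O[Si](C)(C)C(C)(C)C)cc1
F10 | step 6 | methyl (6S)-6-(tert-butyldimethylsilyloxy)-7-[4-(tert-butyldimethylsilyloxy)phenyl]-4-(hydroxymethylidene)-2-methyl-3,5-dioxoheptanoate | COC(=O)C(C)C(=O)C(=CO)C(=O)[C@@H](O[Si](C)(C)C(C)(C)C)Cc1ccc(O[Si](C)(C)C(C)(C)C)cc1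
F11 | step 8 | 4-methylpent-3-enal | CC(C)=CCC=O
F12 | step 8 | 1,1-dibromo-5-methylhexa-1,4-diene | CC(C)=CCC=C(Br)Br
F13 | step 8 | lithium 5-methylhex-4-en-1-yn-1-ide | [Li]C#CCC=C(C)C
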